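The bicyclo[3.2.1]oct-3-ene-2,8-dione is cut through C5–C6 and C1–C7. The C8 ketone with its two bridgeheads and the C2–C4 enone are read as the pentadienyl cation of a titanium-bound 2-methoxy-1,4-benzoquinone, and the trans-diaryl C6–C7 bridge as the (E)-stilbene of fully silylated piceatannol. One asymmetric, perezone-type (5+2) cycloaddition under a chiral titanium TADDOLate closes the five- and seven-membered rings and sets all four stereocentres. The quinone carries bromine at the future C4 for Suzuki attachment of the styryl arm; its extra C3 oxygen is removed through the enol triflate, and six silyl ethers are cleaved last.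

Key step: step 3

Numbering: target numbering is used throughout (C1 bridgehead between the two carbonyls, C2 enone carbonyl, C3, C4 styryl-bearing, C5 bridgehead, C6 bearing the 3,5-dioxygenated aryl, C7 bearing the 3,4-dioxygenated aryl, C8 bridging carbonyl).

Assumption: the route is written for the TADDOLate enantiomer that delivers the (1S,5R,6S,7S) adduct 5; that enantiomer is chosen by a pilot run.

**Step 1**
Reactants: 1 piceatannol, (E)-3,4,3',5'-tetrahydroxystilbene
Product: 2 (E)-3,4,3',5'-tetrakis(triisopropylsilyloxy)stilbene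
Conditions: TIPSCl, imidazole, DMAP (cat.), DMF, 50 °C
Reagents that add atoms: triisopropylsilyl chloride, CC(C)[Si](Cl)(C(C)C)C(C)C
Why: Imidazole-mediated O-silylation caps all four phenols as TIPS ethers, which should survive the titanium Lewis acid, aqueous phosphate and palladium steps and leave at the end under non-basic fluoride conditions.

**Step 2**
Reactants: 3 2-bromo-6-methoxyphenol
Product: 4 2-bromo-6-methoxy-1,4-benzoquinone
Conditions: potassium nitrosodisulfonate (2.5 equiv), KH2PO4, H2O/acetone, 0 °C to rt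
Reagents that add atoms: potassium nitrosodisulfonate, [K+].[K+].[O]N(S(=O)(=O)[O-])S(=O)(=O)[O-]
Why: Teuber oxidation of a phenol with both ortho positions blocked and a free para position should give the p-quinone regioselectively, with bromide and methyl ether untouched.

**Step 3**
Reactants: 4 2-bromo-6-methoxy-1,4-benzoquinone; 2 (E)-3,4,3',5'-tetrakis(triisopropylsilyloxy)stilbene
Product: 5 (1S,5R,6S,7S)-4-bromo-3-hydroxy-6-[3,5-bis(triisopropylsilyloxy)phenyl]-7-[3,4-bis(triisopropylsilyloxy)phenyl]bicyclo[3.2.1]oct-3-ene-2,8-dione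
Conditions: TiCl4/Ti(OiPr)4 (1:1) and TADDOL (gives TiCl2(TADDOLate), 2 equiv; the enantiomer that delivers the drawn adduct), 4 Å MS, CH2Cl2/toluene, −78 °C; then aq. NaHCO3
Reagents that add atoms: none
Why: Tetravalent titanium chelates the carbonyl next to the methoxy group of 4, so the alkene carbon of 2 that bears the 3,5-disilyloxyaryl ring adds to the unsubstituted quinone carbon next to C–Br (new C5–C6 bond), and the 4-silyloxybenzyl cation so formed is captured within the ion pair by the enol-ether carbon (new C1–C7 bond), after which chloride removes the O-methyl group to unveil the C2 ketone. The closest known reaction type is the Lewis acid-promoted, perezone-type (5+2) cycloaddition of 2-alkoxy-1,4-benzoquinones with (E)-propenylarenes, including its chiral titanium TADDOLate variant. The five-membered ring C1–C8–C5–C6–C7 is closed by a 5-(enolexo)-exo-trig collapse of the enol ether on the cation, and the seven-membered ring C1–C2–C3–C4–C5–C6–C7 by the same pair of bonds as the (5+2) union of the pentadienyl unit C1–C5 with the alkene. C6 and C7 should keep the trans relation of the (E)-alkene because collapse is faster than bond rotation, the cation-stabilising C7 aryl should sit endo by stacking over the titanium-bound quinone (leaving the C6 aryl exo), C1 and C5 follow as bridgeheads, and the absolute sense comes from the TADDOLate aryl groups shielding one quinone face. The step needs attack at C5 rather than at the methoxy-bearing side, which chelation secures, and closure at C1 rather than at oxygen or at the enolate carbon C4, which the bromine on C4 and the low temperature should favour.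

**Step 4**
Reactants: 6 3,4-dihydroxybenzaldehyde
Product: 7 3,4-bis(triisopropylsilyloxy)benzaldehyde
Conditions: TIPSCl, imidazole, DMF, rt to 40 °C
Reagents that add atoms: triisopropylsilyl chloride, CC(C)[Si](Cl)(C(C)C)C(C)C
Why: Standard imidazole-mediated silylation of the catechol gives the same protecting group as on the other rings, so that one final operation removes all six.

**Step 5**
Reactants: 7 3,4-bis(triisopropylsilyloxy)benzaldehyde
Product: 8 2-[(E)-2-[3,4-bis(triisopropylsilyloxy)phenyl]ethenyl]-4,4,5,5-tetramethyl-1,3,2-dioxaborolane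
Conditions: bis(pinacolatoboryl)methane, LiTMP (from 2,2,6,6-tetramethylpiperidine and n-BuLi), THF, 0 °C then −78 °C to rt; aq. NH4Cl
Reagents that add atoms: bis(pinacolatoboryl)methane, CC1(C)OB(CB2OC(C)(C)C(C)(C)O2)OC1(C)C
Why: Boron-Wittig olefination, in which the α-boryl carbanion adds to the aldehyde and syn-elimination of O–B from the β-alkoxyboronate should give the (E)-alkenylboronate in one step.

**Step 6**
Reactants: 5 bromo-diosphenol from step 3
Product: 9 (1S,5R,6S,7S)-4-bromo-6-[3,5-bis(triisopropylsilyloxy)phenyl]-7-[3,4-bis(triisopropylsilyloxy)phenyl]-2,8-dioxobicyclo[3.2.1]oct-3-en-3-yl trifluoromethanesulfonate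
Conditions: PhNTf2, Et3N, DMAP (cat.), CH2Cl2, 0 °C to rt
Reagents that add atoms: N-phenylbis(trifluoromethanesulfonimide), O=S(=O)(N(c1ccccc1)S(=O)(=O)C(F)(F)F)C(F)(F)F
Why: O-sulfonylation of the acidic diosphenol hydroxyl (enol triflate formation) turns the superfluous C3 oxygen into a group that palladium can later replace by hydrogen.

**Step 7**
Reactants: 9 bromo enol triflate; 8 (E)-alkenylboronate
Product: 10 (1S,5S,6S,7S)-4-[(E)-2-[3,4-bis(triisopropylsilyloxy)phenyl]ethenyl]-6-[3,5-bis(triisopropylsilyloxy)phenyl]-7-[3,4-bis(triisopropylsilyloxy)phenyl]-2,8-dioxobicyclo[3.2.1]oct-3-en-3-yl trifluoromethanesulfonate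
Conditions: Pd(PPh3)4 (5 mol %), K3PO4, THF/H2O (10:1), 40 °C, 1.05 equiv of 8
Reagents that add atoms: none
Why: Suzuki–Miyaura coupling, in which zerovalent palladium should insert into the C4–Br bond at the β-carbon of the enone much faster than into the α-enol triflate, placing the styryl arm at C4 with its (E) geometry retained.

**Step 8**
Reactants: 10 styryl enol triflate
Product: 11 (1R,5S,6S,7S)-4-[(E)-2-[3,4-bis(triisopropylsilyloxy)phenyl]ethenyl]-6-[3,5-bis(triisopropylsilyloxy)phenyl]-7-[3,4-bis(triisopropylsilyloxy)phenyl]bicyclo[3.2.1]oct-3-ene-2,8-dione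
Conditions: Pd(OAc)2 (10 mol %), PPh3, HCO2H, Bu3N, DMF, 60 °C
Reagents that add atoms: none
Why: Palladium-catalysed formate hydrogenolysis of the enol triflate (oxidative addition, formate exchange, decarboxylation, reductive elimination) should replace C3–O by C3–H without touching the dienone or the styryl double bond.

**Step 9**
Reactants: 11 hexakis(triisopropylsilyl) ether
Product: 12 (1R,5S,6S,7S)-7-(3,4-dihydroxyphenyl)-6-(3,5-dihydroxyphenyl)-4-[(E)-2-(3,4-dihydroxyphenyl)ethenyl]bicyclo[3.2.1]oct-3-ene-2,8-dione (target)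
Conditions: HF·pyridine, THF/pyridine, 0 °C to rt, under argon
Reagents that add atoms: none
Why: Fluoride-driven Si–O cleavage under mildly acidic, non-basic conditions should free the six phenols without phenoxide-triggered retro-Michael opening of the C1–C7 bond, and no stereocentre can epimerise because both α-carbons of the C8 ketone are bridgeheads.

**Compound list**

1 | piceatannol, (E)-3,4,3',5'-tetrahydroxystilbene | Oc1cc(O)cc(/C=C/c2ccc(O)c(O)c2)c1 | starting material
2 | (E)-3,4,3',5'-tetrakis(triisopropylsilyloxy)stilbene | CC(C)[Si](C(C)C)(C(C)C)Oc1cc(O[Si](C(C)C)(C(C)C)C(C)C)cc(/C=C/c2ccc(O[Si](C(C)C)(C(C)C)C(C)C)c(O[Si](C(C)C)(C(C)C)C(C)C)c2)c1 | intermediate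
3 | 2-bromo-6-methoxyphenol | COc1cccc(Br)c1O | starting material
4 | 2-bromo-6-methoxy-1,4-benzoquinone | COC1=CC(=O)C=C(Br)C1=O | intermediate
5 | (1S,5R,6S,7S)-4-bromo-3-hydroxy-6-[3,5-bis(triisopropylsilyloxy)phenyl]-7-[3,4-bis(triisopropylsilyloxy)phenyl]bicyclo[3.2.1]oct-3-ene-2,8-dione | O=C1C(O)=C(Br)[C@H]2C(=O)[C@@H]1[C@@H](c1ccc(O[Si](C(C)C)(C(C)C)C(C)C)c(O[Si](C(C)C)(C(C)C)C(C)C)c1)[C@@H]2c1cc(O[Si](C(C)C)(C(C)C)C(C)C)cc(O[Si](C(C)C)(C(C)C)C(C)C)c1 | intermediate
6 | 3,4-dihydroxybenzaldehyde | O=Cc1ccc(O)c(O)c1 | starting material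
7 | 3,4-bis(triisopropylsilyloxy)benzaldehyde | O=Cc1ccc(O[Si](C(C)C)(C(C)C)C(C)C)c(O[Si](C(C)C)(C(C)C)C(C)C)c1 | intermediate
8 | 2-[(E)-2-[3,4-bis(triisopropylsilyloxy)phenyl]ethenyl]-4,4,5,5-tetramethyl-1,3,2-dioxaborolane | CC1(C)OB(/C=C/c2ccc(O[Si](C(C)C)(C(C)C)C(C)C)c(O[Si](C(C)C)(C(C)C)C(C)C)c2)OC1(C)C | intermediate
9 | (1S,5R,6S,7S)-4-bromo-6-[3,5-bis(triisopropylsilyloxy)phenyl]-7-[3,4-bis(triisopropylsilyloxy)phenyl]-2,8-dioxobicyclo[3.2.1]oct-3-en-3-yl trifluoromethanesulfonate | O=C1C(OS(=O)(=O)C(F)(F)F)=C(Br)[C@H]2C(=O)[C@@H]1[C@@H](c1ccc(O[Si](C(C)C)(C(C)C)C(C)C)c(O[Si](C(C)C)(C(C)C)C(C)C)c1)[C@@H]2c1cc(O[Si](C(C)C)(C(C)C)C(C)C)cc(O[Si](C(C)C)(C(C)C)C(C)C)c1 | intermediate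
10 | (1S,5S,6S,7S)-4-[(E)-2-[3,4-bis(triisopropylsilyloxy)phenyl]ethenyl]-6-[3,5-bis(triisopropylsilyloxy)phenyl]-7-[3,4-bis(triisopropylsilyloxy)phenyl]-2,8-dioxobicyclo[3.2.1]oct-3-en-3-yl trifluoromethanesulfonate | O=C1C(OS(=O)(=O)C(F)(F)F)=C(/C=C/c2ccc(O[Si](C(C)C)(C(C)C)C(C)C)c(O[Si](C(C)C)(C(C)C)C(C)C)c2)[C@H]2C(=O)[C@@H]1[C@@H](c1ccc(O[Si](C(C)C)(C(C)C)C(C)C)c(O[Si](C(C)C)(C(C)C)C(C)C)c1)[C@@H]2c1cc(O[Si](C(C)C)(C(C)C)C(C)C)cc(O[Si](C(C)C)(C(C)C)C(C)C)c1 | intermediate
11 | (1R,5S,6S,7S)-4-[(E)-2-[3,4-bis(triisopropylsilyloxy)phenyl]ethenyl]-6-[3,5-bis(triisopropylsilyloxy)phenyl]-7-[3,4-bis(triisopropylsilyloxy)phenyl]bicyclo[3.2.1]oct-3-ene-2,8-dione | O=C1C=C(/C=C/c2ccc(O[Si](C(C)C)(C(C)C)C(C)C)c(O[Si](C(C)C)(C(C)C)C(C)C)c2)[C@H]2C(=O)[C@@H]1[C@@H](c1ccc(O[Si](C(C)C)(C(C)C)C(C)C)c(O[Si](C(C)C)(C(C)C)C(C)C)c1)[C@@H]2c1cc(O[Si](C(C)C)(C(C)C)C(C)C)cc(O[Si](C(C)C)(C(C)C)C(C)C)c1 | intermediate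
12 | (1R,5S,6S,7S)-7-(3,4-dihydroxyphenyl)-6-(3,5-dihydroxyphenyl)-4-[(E)-2-(3,4-dihydroxyphenyl)ethenyl]bicyclo[3.2.1]oct-3-ene-2,8-dione | O=C1C=C(/C=C/c2ccc(O)c(O)c2)[C@H]2C(=O)[C@@H]1[C@@H](c1ccc(O)c(O)c1)[C@@H]2c1cc(O)cc(O)c1 | target

**Step count and risks**

Total steps: 9. Longest linear sequence: 6 (steps 2, 3, 6, 7, 8, 9 from 3; equally 1, 3, 6, 7, 8, 9 from 1).

Steps most likely to fail:

1. Step 3. The ion pair may collapse through the enolate carbon or the carbonyl oxygen instead of C1, giving cyclobutane or dihydrobenzofuran skeletons, and the titanium complex may discriminate the faces poorly with a hindered 1,2-diarylalkene. Fallback: leave the quinone manifold and generate the pentadienyl cation at the resorcinol oxidation level, with absolute configuration by separation instead of catalyst control. It sets out from 2 and bought 5-bromobenzene-1,3-diol. Mono-silylation (TIPSCl 1 equiv, imidazole, DMF) gives 3-bromo-5-(triisopropylsilyloxy)phenol F1. Oxidation of F1 with PhI(OAc)2 in (CF3)2CHOH/CH2Cl2 at −40 °C in the presence of 2 should give the phenoxonium ion, which the stilbene attacks at a ring carbon next to C–Br and which the silyl enol ether carbon then closes (a phenol-oxidative (5+2) cycloaddition). Either site of first attack leads to the same constitution and, after silyl loss, to the racemic bromo-enone. Preparative chromatography on a chiral stationary phase then gives (1R,5R,6S,7S)-4-bromo-6-[3,5-bis(triisopropylsilyloxy)phenyl]-7-[3,4-bis(triisopropylsilyloxy)phenyl]bicyclo[3.2.1]oct-3-ene-2,8-dione F2. Suzuki–Miyaura coupling of F2 with 8 (Pd(PPh3)4, K3PO4, THF/H2O) comes back to the route at 11, so steps 6 and 8 fall away.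

2. Step 7. Palladium may also insert into the enol triflate (double coupling), or the aqueous base may cleave the non-enolisable β-diketone. Fallback: attach the styryl arm before the cycloaddition. It sets out from 3 and 8. Suzuki–Miyaura coupling (Pd(dppf)Cl2, K3PO4, dioxane/H2O) gives 2-methoxy-6-[(E)-2-[3,4-bis(triisopropylsilyloxy)phenyl]ethenyl]phenol F3. Teuber oxidation as in step 2 gives 2-methoxy-6-[(E)-2-[3,4-bis(triisopropylsilyloxy)phenyl]ethenyl]-1,4-benzoquinone F4. Cycloaddition of F4 with 2 under the step 3 conditions gives (1S,5S,6S,7S)-3-hydroxy-4-[(E)-2-[3,4-bis(triisopropylsilyloxy)phenyl]ethenyl]-6-[3,5-bis(triisopropylsilyloxy)phenyl]-7-[3,4-bis(triisopropylsilyloxy)phenyl]bicyclo[3.2.1]oct-3-ene-2,8-dione F5. Triflation of F5 under the step 6 conditions comes back to the route at 10.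

3. Step 9. Once the 4-hydroxyl of the C7 aryl is free, the C1–C7 bond may open by retro-Michael fragmentation through a quinone methide and re-close through oxygen, and the catechols may oxidise in air. Fallback: trap the phenols as they are released, then unmask under neutral conditions. It sets out from 11. Desilylative acetylation (CsF, Ac2O, DMF, 0 °C) gives the hexaacetate (1R,5S,6S,7S)-7-(3,4-diacetoxyphenyl)-6-(3,5-diacetoxyphenyl)-4-[(E)-2-(3,4-diacetoxyphenyl)ethenyl]bicyclo[3.2.1]oct-3-ene-2,8-dione F6, which can be purified. Neutral transesterification of F6 (NH4OAc, MeOH/H2O, rt, argon) comes back to the route at 12.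

**Further compounds**

F1 | step 3 | 3-bromo-5-(triisopropylsilyloxy)phenol | Oc1cc(Br)cc(O[Si](C(C)C)(C(C)C)C(C)C)c1
F2 | step 3 | (1R,5R,6S,7S)-4-bromo-6-[3,5-bis(triisopropylsilyloxy)phenyl]-7-[3,4-bis(triisopropylsilyloxy)phenyl]bicyclo[3.2.1]oct-3-ene-2,8-dione | O=C1C=C(Br)[C@H]2C(=O)[C@@H]1[C@@H](c1ccc(O[Si](C(C)C)(C(C)C)C(C)C)c(O[Si](C(C)C)(C(C)C)C(C)C)c1)[C@@H]2c1cc(O[Si](C(C)C)(C(C)C)C(C)C)cc(O[Si](C(C)C)(C(C)C)C(C)C)c1
F3 | step 7 | 2-methoxy-6-[(E)-2-[3,4-bis(triisopropylsilyloxy)phenyl]ethenyl]phenol | COc1cccc(/C=C/c2ccc(O[Si](C(C)C)(C(C)C)C(C)C)c(O[Si](C(C)C)(C(C)C)C(C)C)c2)c1O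
F4 | step 7 | 2-methoxy-6-[(E)-2-[3,4-bis(triisopropylsilyloxy)phenyl]ethenyl]-1,4-benzoquinone | COC1=CC(=O)C=C(/C=C/c2ccc(O[Si](C(C)C)(C(C)C)C(C)C)c(O[Si](C(C)C)(C(C)C)C(C)C)c2)C1=O
F5 | step 7 | (1S,5S,6S,7S)-3-hydroxy-4-[(E)-2-[3,4-bis(triisopropylsilyloxy)phenyl]ethenyl]-6-[3,5-bis(triisopropylsilyloxy)phenyl]-7-[3,4-bis(triisopropylsilyloxy)phenyl]bicyclo[3.2.1]oct-3-ene-2,8-dione | O=C1C(O)=C(/C=C/c2ccc(O[Si](C(C)C)(C(C)C)C(C)C)c(O[Si](C(C)C)(C(C)C)C(C)C)c2)[C@H]2C(=O)[C@@H]1[C@@H](c1ccc(O[Si](C(C)C)(C(C)C)C(C)C)c(O[Si](C(C)C)(C(C)C)C(C)C)c1)[C@@H]2c1cc(O[Si](C(C)C)(C(C)C)C(C)C)cc(O[Si](C(C)C)(C(C)C)C(C)C)c1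
F6 | step 9 | (1R,5S,6S,7S)-7-(3,4-diacetoxyphenyl)-6-(3,5-diacetoxyphenyl)-4-[(E)-2-(3,4-diacetoxyphenyl)ethenyl]bicyclo[3.2.1]oct-3-ene-2,8-dione | O=C1C=C(/C=C/c2ccc(OC(C)=O)c(OC(C)=O)c2)[C@H]2C(=O)[C@@H]1[C@@H](c1ccc(OC(C)=O)c(OC(C)=O)c1)[C@@H]2c1cc(OC(C)=O)cc(OC(C)=O)c1
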